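The constants of this coupling are not given, so the readings must stand in for them.

| flask | starting material | coupling partner | remark | time |
|---|---|---|---|---|
| summer | 20 mM | 0.95 equiv | run made earlier |  |
| dawn | 20 mM | 1.3 equiv | run made earlier |  |
| autumn | 20 mM | 2.1 equiv | run made earlier |  |
| Sunday's | 20 mM | 0.950 equiv (fed, over 5.0 min) | all else is in the flask from the start; the feed brings no volume worth counting | 6.0 min |
| Saturday's | 20 mM | 0.950 equiv | everything together at the start | 6.0 min |
| Friday's | 20 mM (fed, over 5.0 min) | 0.950 equiv | all else is in the flask from the start; the feed brings no volume worth counting | 6.0 min |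

| run | time / min | side product / % | bis adduct / % |
|---|---|---|---|
| summer | 0.500 | 0.7 | 3.3 |
| summer | 1.50 | 1.7 | 8.9 |
| summer | 3.00 | 6.1 | 11.2 |
| summer | 4.00 | 9.7 | 9.3 |
| summer | 6.00 | 14.2 | 6.0 |
| dawn | 0.500 | 0.7 | 4.3 |
| dawn | 1.50 | 2.5 | 14.8 |
| dawn | 3.00 | 13.1 | 16.2 |
| dawn | 4.00 | 18.9 | 14.3 |
| dawn | 6.00 | 28.2 | 9.8 |
| autumn | 0.500 | 0.8 | 10.4 |
| autumn | 0.833 | 2.3 | 18.9 |
| autumn | 1.50 | 8.9 | 27.8 |
| autumn | 3.00 | 31.7 | 27.1 |
| autumn | 6.00 | 62.3 | 14.7 |

(scatter of a reading: 0.5 percentage points)



* the flask that comes out highest in amount of side product, in percent of the starting material charged, or "all alike" when all lie within 1.5 percentage points (Sunday's / Saturday's / Friday's / all alike)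
* side product at the end, in percent of the starting material charged, Sunday's
* side product at the end, in percent of the starting material charged, Saturday's
* side product at the end, in percent of the starting material charged, Friday's

How fast does bis adduct turn into side product? The burn constant is the side product gained per minute over the bis adduct standing, a pseudo-first-order constant. The summer run reads 0.294 /min between 4.00 min and 6.00 min. Early in that run it reads a slower 0.164 /min. The autumn run, with more coupling partner, reads a faster 0.488 /min between 3.00 min and 6.00 min. So in these readings the burn climbs as the runs go on.

Then what does a late start cost? Saturday's repeats the summer charges, so this reckoning takes the summer reading, 14.2%, for it. A steady feed delivers on average at 2.50 min, so this reckoning reads each fed flask at 3.50 min on the batch clock. That puts the estimate for Sunday's at the summer value there, 7.90%. Friday's holds its coupling partner from the start while starting material arrives, so this reckoning borrows the dawn run, with its larger charge of coupling partner, as a rough stand-in, and the dawn value there is 16.0%. The mean of the two gives an estimate for Friday's of 11.9%, lower than the estimate for Saturday's.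

The forecast names Saturday's, with 5% for Sunday's, 14.3% for Saturday's and 11.5% for Friday's, holding for Sunday's slow feed that “bis and promoter arrive late”. Its Sunday's figure lies below this reckoning's.

    starting material + coupling partner → first product + released group (k = 0.800 /M/s)
    coupling partner + first product → bis adduct + released group (k = 0.400 /M/s)
    bis adduct + released group → side product (k = 0.353 /M/s)

Saturday's comes out highest at 15.0%, as the forecast chose, with Friday's at 10.7% and Sunday's at 5.96%. Sunday's made half of its side product after the feed ended, gaining 3 percentage points. The burn constant on its bis adduct over that stretch gives 2.8 points. Saturday's flask, read on to 10 min, holds 20.2% side product, and the burn constant on its bis adduct from 6.0 min gives 20.1%.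

Readings and results were generated by integration with made-up constants; noise was put on by code.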